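**Retrosynthetic overview**

1. Target 28 ⇐ late C9 angelate (Yamaguchi), C13 methylene (Mannich/elimination) and removal of the aryl and silyl ethers; the 12,6-lactone ⇐ oxidative lactonisation of triol 19; the C6 carbinol, the C10 carbinol and C1H2 ⇐ one LiAlH4 reduction of epoxy keto ester 18.
2. Ten-membered carbocycle: keto ester 17 ⇐ dialkenyl carbinol 14 by anionic oxy-Cope ring expansion that forms C8–C9 (C1–C6 breaks), with the enolate alkylated at C7 in the same flask.
3. Enabling feature: C6–O and C10–O are 1,5-related across the carbocycle with C7–C8–C9 between them, a latent C6=O / C10=C1 hex-5-enone. Because C4=C5 is cis, reconnecting C1 to C6 gives an ordinary cyclohexene (C1–C6), and the C9 oxygen can ride in as the terminus of an E enol ether.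
4. 14 ⇐ enone 13 + vinyl Grignard; 13 ⇐ quinone monoketal 9 + alkenylboronate 7 (rhodium-catalysed asymmetric 1,4-addition), then Luche reduction; 7 ⇐ 4-methoxyphenol, trichloroethylene, MeI and pinacolborane.
5. Ring order: six-membered carbocycle (from an arene) → ten-membered carbocycle (key step) → γ-lactone (step 13).

Key step: step 10

Remark: the ester in the SMILES has carbonyl and β-methyl cis, so it is an angelate; germacrane numbering is used (ring C1–C10, C11–C13 on C7, C14 on C10, C15 on C4), α/β refer to the usual projection (ring numbered counter-clockwise, β toward the viewer), and the target is 9β-angeloyloxy-3β,10α-dihydroxygermacra-4Z,11(13)-dien-12,6α-olide (3S,6R,7S,9S,10S; H-6 β, H-7 α).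

**Route**

Step 1
Reactants: 1 4-methoxyphenol; 2 trichloroethylene
Product: 3 (E)-1-[(1,2-dichloroethenyl)oxy]-4-methoxybenzene
Conditions: K2CO3, DMF, 70 °C
Reagents that add atoms: none
Why: O-vinylation of a phenoxide with trichloroethylene (elimination to dichloroacetylene, then anti addition of the phenol) is the standard entry to aryl (E)-1,2-dichlorovinyl ethers.

Step 2
Reactants: 3 (E)-1-[(1,2-dichloroethenyl)oxy]-4-methoxybenzene
Product: 6 1-methoxy-4-(prop-1-yn-1-yloxy)benzene, via chloroalkyne 4 (not isolated), via lithium acetylide 5 (not isolated)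
Conditions: n-BuLi (2.2 equiv), THF, −78 → −40 °C; then MeI, DMPU, −78 °C → rt
Reagents that add atoms: iodomethane, CI
Why: dehydrochlorination to the chloroalkyne, chlorine–lithium exchange and C-methylation of the acetylide is the established dichlorovinyl ether route to 1-alkynyl ethers, and no stereocentre is formed.

Step 3
Reactants: 6 1-methoxy-4-(prop-1-yn-1-yloxy)benzene
Product: 7 (Z)-2-[1-(4-methoxyphenoxy)prop-1-en-2-yl]-4,4,5,5-tetramethyl-1,3,2-dioxaborolane
Conditions: pinacolborane, (C5H5)2Zr(H)Cl (5 mol %), Et3N (10 mol %), CH2Cl2, rt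
Reagents that add atoms: pinacolborane, [H]B1OC(C)(C)C(C)(C)O1
Why: zirconium-catalysed syn-hydroboration of the ynol ether places boron on the alkyne carbon remote from oxygen (the nucleophilic and less hindered terminus), so boron and the aryloxy group end up trans, which fixes the later E enol ether geometry.

Step 4
Reactants: 8 4-methoxy-2-methylphenol
Product: 9 4,4-dimethoxy-2-methylcyclohexa-2,5-dien-1-one
Conditions: PhI(OAc)2, MeOH, 0 °C
Reagents that add atoms: methanol, CO
Why: oxidative dearomatisation of a para-methoxyphenol in methanol gives the quinone monoketal with the free carbonyl next to the methyl-bearing carbon.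

Step 5
Reactants: 9 4,4-dimethoxy-2-methylcyclohexa-2,5-dien-1-one; 7 (Z)-alkenylboronate
Product: 10 (5S)-4,4-dimethoxy-5-[(1E)-1-(4-methoxyphenoxy)prop-1-en-2-yl]-2-methylcyclohex-2-en-1-one
Conditions: [Rh(OH)(C8H12)]2 (2.5 mol %, C8H12 = 1,5-cyclooctadiene), (S)-BINAP (6 mol %), KOH (0.5 equiv), 1,4-dioxane/H2O (10:1), 40 °C
Reagents that add atoms: none
Why: the rhodium-catalysed asymmetric 1,4-addition of an alkenylboron reagent (Hayashi–Miyaura reaction) should occur at the unsubstituted enone because the α-methyl enone is unreactive, (S)-BINAP (the antipode that gives 3S adducts of cyclohex-2-enone) is expected to set the new centre (C1, germacrane numbering) as S, and with boron and OAr trans no β-aryloxy elimination from the alkenylrhodium is possible.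

Step 6
Reactants: 10 (5S)-ketone
Product: 11 (1S,5S)-4,4-dimethoxy-5-[(1E)-1-(4-methoxyphenoxy)prop-1-en-2-yl]-2-methylcyclohex-2-en-1-ol
Conditions: NaBH4, CeCl3·7H2O, MeOH, −78 °C
Reagents that add atoms: none
Why: Luche 1,2-reduction, in which hydride should add to the carbonyl face anti to the C1 alkenyl group as in other 5-substituted cyclohex-2-enones, giving the cis allylic alcohol (C3 S).

Step 7
Reactants: 11 (1S,5S)-allylic alcohol
Product: 12 tert-butyl{[(1S,5S)-4,4-dimethoxy-5-[(1E)-1-(4-methoxyphenoxy)prop-1-en-2-yl]-2-methylcyclohex-2-en-1-yl]oxy}dimethylsilane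
Conditions: TBSCl, imidazole, DMF, rt
Reagents that add atoms: tert-butyldimethylsilyl chloride, CC(C)(C)[Si](C)(C)Cl
Why: standard silylation of a secondary allylic alcohol.

Step 8
Reactants: 12 silyl ether ketal
Product: 13 (4S,6S)-4-[(tert-butyldimethylsilyl)oxy]-6-[(1E)-1-(4-methoxyphenoxy)prop-1-en-2-yl]-3-methylcyclohex-2-en-1-one
Conditions: PPTS (10 mol %), acetone/H2O (10:1), 0 °C → rt
Reagents that add atoms: water, O
Why: acid-catalysed hydrolysis of the allylic dimethyl ketal passes through an allyl-stabilised oxocarbenium ion and should be far faster than C-protonation of the β,β-disubstituted aryl enol ether or cleavage of the silyl ether.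

Step 9
Reactants: 13 (4S,6S)-enone
Product: 14 (1S,4S,6S)-4-[(tert-butyldimethylsilyl)oxy]-1-ethenyl-6-[(1E)-1-(4-methoxyphenoxy)prop-1-en-2-yl]-3-methylcyclohex-2-en-1-ol
Conditions: CH2=CHMgBr (3 equiv), CeCl3 (3 equiv), THF, −78 °C
Reagents that add atoms: vinylmagnesium bromide, C=C[Mg]Br
Why: organocerium 1,2-addition to the enone (no enolisation, no 1,4-addition) should take place anti to the adjacent C1 alkenyl group and the C3 silyloxy group, giving the trans-dialkenyl carbinol (C6 S) with OH axial and vinyl, alkenyl and OTBS all equatorial.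

Step 10
Reactants: 14 (1S,4S,6S)-dialkenyl carbinol
Product: 17 methyl 2-[(1(10)E,4Z)-3β-(tert-butyldimethylsilyloxy)-9β-(4-methoxyphenoxy)-4,10-dimethyl-6-oxocyclodeca-1(10),4-dien-7β-yl]acetate (germacrane locants; 3S,7S,9S), via potassium alkoxide 15 (not isolated), via potassium enolate 16 (not isolated)
Conditions: KN(SiMe3)2 (1.1 equiv), 18-crown-6 (1.2 equiv), THF, −78 → 0 °C; then BrCH2CO2Me (2 equiv), −78 → −20 °C
Reagents that add atoms: methyl bromoacetate, COC(=O)CBr
Why: Deprotonation gives the tertiary, doubly allylic alkoxide 15, which should undergo an anionic oxy-Cope [3,3]-sigmatropic rearrangement (closest precedent: ring expansion of trans-1,2-dialkenylcyclohexanols to cyclodec-5-enones with in-flask alkylation of the enolate), in which C1–C6 breaks while C8–C9 forms, so the cyclohexene (C1–C6) is expanded by four atoms into the ten-membered carbocycle and enolate 16 is released regiospecifically at C6/C7. The ring is closed in a sigmatropic mode through a chair transition state in which the ring bonds C6–C5 and C1–C2 and the aryloxy group on C9 are equatorial and only O− is axial, which is the ground-state conformer of 14. C9 is set by chirality transfer from C1 and C6 (both destroyed) together with the E geometry of the enol ether (equatorial OAr gives 9S, 9β), the 1(10) olefin is E because C2 is equatorial, and the 4Z olefin is inherited from the cyclohexene. C7 is set when methyl bromoacetate attacks the outer face of the E-configured enolate, whose inner face is covered transannularly by the C1=C10 olefin in the crossed conformer in which 16 is born (side chain β, H-7 α, 7S). The step needs chair over boat (secured by the trans-diequatorial alkenyl groups), [3,3] shift over alkoxide fragmentation (secured by the low temperature at which a doubly allylic potassium alkoxide rearranges) and C- over O-alkylation (soft primary bromide at −78 °C).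

Step 11
Reactants: 17 keto ester
Product: 18 methyl 2-[(4Z)-1β,10α-epoxy-3β-(tert-butyldimethylsilyloxy)-9β-(4-methoxyphenoxy)-4,10-dimethyl-6-oxocyclodec-4-en-7β-yl]acetate
Conditions: mCPBA (1.1 equiv), NaHCO3, CH2Cl2, 0 °C
Reagents that add atoms: 3-chloroperoxybenzoic acid, OOC(=O)c1cccc(Cl)c1
Why: Prilezhaev epoxidation, in which the enone olefin is inert and the peracid should attack the exposed outer face of the E-1(10) olefin in the crossed conformer with the C14 methyl β, giving the 1β,10α-epoxide (C10 S).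

Step 12
Reactants: 18 epoxy keto ester
Product: 19 (4Z)-3β-(tert-butyldimethylsilyloxy)-7β-(2-hydroxyethyl)-9β-(4-methoxyphenoxy)-4,10β-dimethylcyclodec-4-ene-6α,10α-diol
Conditions: LiAlH4 (excess), THF, −78 °C → 50 °C
Reagents that add atoms: none
Why: LiAlH4 reduction, in which hydride should add 1,2 to the C6 ketone from the β face anti to the axial C7–H (6α-OH, oxygen on the periphery), reduce the ester to the primary alcohol, and open the epoxide by SN2 attack at the less substituted C1, leaving the tertiary 10α-hydroxyl.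

Step 13
Reactants: 19 triol
Product: 21 3β-(tert-butyldimethylsilyloxy)-10α-hydroxy-9β-(4-methoxyphenoxy)-13-norgermacr-4Z-en-12,6α-olide, via lactol 20 (not isolated)
Conditions: TEMPO (20 mol %), PhI(OAc)2 (3 equiv), CH2Cl2, rt
Reagents that add atoms: none
Why: oxoammonium (TEMPO) oxidation is selective for the primary alcohol, the aldehyde is trapped by the C6 hydroxyl as the lactol, and this is oxidised on to the trans-fused γ-lactone (oxidative lactonisation of a 1,4-diol).

Step 14
Reactants: 21 hydroxy lactone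
Product: 24 3β-(tert-butyldimethylsilyloxy)-10α-hydroxy-9β-(4-methoxyphenoxy)germacra-4Z,11(13)-dien-12,6α-olide, via Mannich base 22 (not isolated), via ammonium iodide 23 (not isolated)
Conditions: LiN(iPr)2 (2.5 equiv), THF, −78 °C; [Me2N=CH2]I, −78 °C → rt; then MeI, MeOH, rt; then NaHCO3 (aq), CH2Cl2
Reagents that add atoms: N,N-dimethylmethyleneiminium iodide, C=[N+](C)C.[I-]; iodomethane, CI (enters intermediate 23 only)
Why: Mannich reaction of the lactone enolate (the C10 alkoxide is a spectator), N-methylation and E1cB elimination of trimethylamine is the classical α-methylenation of γ-butyrolactones.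

Step 15
Reactants: 24 aryl ether
Product: 25 3β-(tert-butyldimethylsilyloxy)-9β,10α-dihydroxygermacra-4Z,11(13)-dien-12,6α-olide
Conditions: (NH4)2Ce(NO3)6 (2.5 equiv), pyridine, MeCN/H2O (4:1), 0 °C
Reagents that add atoms: none
Why: oxidative removal of the para-methoxyphenyl ether (arene oxidation to the quinone, C9–O bond untouched) should be compatible with the buffered silyl ether and the unsaturated lactone.

Step 16
Reactants: 25 diol; 26 angelic acid
Product: 27 9β-angeloyloxy-3β-(tert-butyldimethylsilyloxy)-10α-hydroxygermacra-4Z,11(13)-dien-12,6α-olide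
Conditions: 26, 2,4,6-Cl3C6H2COCl, Et3N, toluene, rt; then 25, 80 °C
Reagents that add atoms: none
Why: Yamaguchi mixed-anhydride esterification without a nucleophilic catalyst should acylate the secondary C9 hydroxyl (the tertiary C10 hydroxyl is inert) and is the standard way to introduce an angelate without Z to E isomerisation.

Step 17
Reactants: 27 silyl ether
Product: 28 9β-angeloyloxy-3β,10α-dihydroxygermacra-4Z,11(13)-dien-12,6α-olide (CNP0549192.1)
Conditions: HF·pyridine, pyridine, THF, 0 °C → rt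
Reagents that add atoms: none
Why: buffered fluoride desilylation of the allylic silyl ether should leave the angelate and the α-methylene lactone intact.

**Compound list**

1 | 4-methoxyphenol | COc1ccc(O)cc1 | starting material
2 | trichloroethylene | ClC=C(Cl)Cl | starting material
3 | (E)-1-[(1,2-dichloroethenyl)oxy]-4-methoxybenzene | Cl/C=C(/Cl)Oc1ccc(OC)cc1 | intermediate
4 | 1-[(chloroethynyl)oxy]-4-methoxybenzene | ClC#COc1ccc(OC)cc1 | intermediate
5 | lithium (4-methoxyphenoxy)acetylide | [Li]C#COc1ccc(OC)cc1 | intermediate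
6 | 1-methoxy-4-(prop-1-yn-1-yloxy)benzene | CC#COc1ccc(OC)cc1 | intermediate
7 | (Z)-2-[1-(4-methoxyphenoxy)prop-1-en-2-yl]-4,4,5,5-tetramethyl-1,3,2-dioxaborolane | C/C(B1OC(C)(C)C(C)(C)O1)=C\Oc1ccc(OC)cc1 | intermediate
8 | 4-methoxy-2-methylphenol | COc1ccc(O)c(C)c1 | starting material
9 | 4,4-dimethoxy-2-methylcyclohexa-2,5-dien-1-one | COC1(OC)C=CC(=O)C(C)=C1 | intermediate
10 | (5S)-4,4-dimethoxy-5-[(1E)-1-(4-methoxyphenoxy)prop-1-en-2-yl]-2-methylcyclohex-2-en-1-one | COC1(OC)C=C(C)C(=O)C[C@H]1/C(C)=C/Oc1ccc(OC)cc1 | intermediate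
11 | (1S,5S)-4,4-dimethoxy-5-[(1E)-1-(4-methoxyphenoxy)prop-1-en-2-yl]-2-methylcyclohex-2-en-1-ol | COC1(OC)C=C(C)[C@@H](O)C[C@H]1/C(C)=C/Oc1ccc(OC)cc1 | intermediate
12 | tert-butyldimethylsilyl ether of 11 | COC1(OC)C=C(C)[C@@H](O[Si](C)(C)C(C)(C)C)C[C@H]1/C(C)=C/Oc1ccc(OC)cc1 | intermediate
13 | (4S,6S)-4-[(tert-butyldimethylsilyl)oxy]-6-[(1E)-1-(4-methoxyphenoxy)prop-1-en-2-yl]-3-methylcyclohex-2-en-1-one | O=C1C=C(C)[C@@H](O[Si](C)(C)C(C)(C)C)C[C@H]1/C(C)=C/Oc1ccc(OC)cc1 | intermediate
14 | (1S,4S,6S)-4-[(tert-butyldimethylsilyl)oxy]-1-ethenyl-6-[(1E)-1-(4-methoxyphenoxy)prop-1-en-2-yl]-3-methylcyclohex-2-en-1-ol | C=C[C@]1(O)C=C(C)[C@@H](O[Si](C)(C)C(C)(C)C)C[C@H]1/C(C)=C/Oc1ccc(OC)cc1 | intermediate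
15 | potassium alkoxide of 14 | C=C[C@]1([O-])C=C(C)[C@@H](O[Si](C)(C)C(C)(C)C)C[C@H]1/C(C)=C/Oc1ccc(OC)cc1.[K+] | intermediate
16 | potassium (1(10)E,4Z,6Z)-cyclodecatrien-6-olate (C6=C7 enolate; 3β-OTBS, 9β-OAr) | C1/C=C(\[O-])/C=C(C)\[C@@H](O[Si](C)(C)C(C)(C)C)C/C=C(\C)[C@H]1Oc2ccc(OC)cc2.[K+] | intermediate
17 | methyl 2-[(1(10)E,4Z)-3β-(tert-butyldimethylsilyloxy)-9β-(4-methoxyphenoxy)-4,10-dimethyl-6-oxocyclodeca-1(10),4-dien-7β-yl]acetate | COC(=O)C[C@@H]1C[C@H](Oc2ccc(OC)cc2)/C(C)=C/C[C@H](O[Si](C)(C)C(C)(C)C)/C(C)=C\C1=O | intermediate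
18 | methyl 2-[(4Z)-1β,10α-epoxy-3β-(tert-butyldimethylsilyloxy)-9β-(4-methoxyphenoxy)-4,10-dimethyl-6-oxocyclodec-4-en-7β-yl]acetate | COC(=O)C[C@@H]1C[C@H](Oc2ccc(OC)cc2)[C@@]3(C)O[C@@H]3C[C@H](O[Si](C)(C)C(C)(C)C)/C(C)=C\C1=O | intermediate
19 | (4Z)-3β-(tert-butyldimethylsilyloxy)-7β-(2-hydroxyethyl)-9β-(4-methoxyphenoxy)-4,10β-dimethylcyclodec-4-ene-6α,10α-diol | OCC[C@@H]1C[C@H](Oc2ccc(OC)cc2)[C@@](C)(O)CC[C@H](O[Si](C)(C)C(C)(C)C)/C(C)=C\[C@H]1O | intermediate
20 | lactol of 21 (C12 hemiacetal, either epimer) | C1C(O)O[C@@H]2/C=C(/C)[C@@H](O[Si](C)(C)C(C)(C)C)CC[C@](C)(O)[C@@H](Oc3ccc(OC)cc3)C[C@@H]12 | intermediate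
21 | 3β-(tert-butyldimethylsilyloxy)-10α-hydroxy-9β-(4-methoxyphenoxy)-13-norgermacr-4Z-en-12,6α-olide | C1C(=O)O[C@@H]2/C=C(/C)[C@@H](O[Si](C)(C)C(C)(C)C)CC[C@](C)(O)[C@@H](Oc3ccc(OC)cc3)C[C@@H]12 | intermediate
22 | 13-(dimethylamino) derivative of 21 (Mannich base, C11 epimers) | CN(C)CC1C(=O)O[C@@H]2/C=C(/C)[C@@H](O[Si](C)(C)C(C)(C)C)CC[C@](C)(O)[C@@H](Oc3ccc(OC)cc3)C[C@@H]12 | intermediate
23 | 13-(trimethylammonio) derivative of 21, iodide | C[N+](C)(C)CC1C(=O)O[C@@H]2/C=C(/C)[C@@H](O[Si](C)(C)C(C)(C)C)CC[C@](C)(O)[C@@H](Oc3ccc(OC)cc3)C[C@@H]12.[I-] | intermediate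
24 | 3β-(tert-butyldimethylsilyloxy)-10α-hydroxy-9β-(4-methoxyphenoxy)germacra-4Z,11(13)-dien-12,6α-olide | C=C1C(=O)O[C@@H]2/C=C(/C)[C@@H](O[Si](C)(C)C(C)(C)C)CC[C@](C)(O)[C@@H](Oc3ccc(OC)cc3)C[C@@H]12 | intermediate
25 | 3β-(tert-butyldimethylsilyloxy)-9β,10α-dihydroxygermacra-4Z,11(13)-dien-12,6α-olide | C=C1C(=O)O[C@@H]2/C=C(/C)[C@@H](O[Si](C)(C)C(C)(C)C)CC[C@](C)(O)[C@@H](O)C[C@@H]12 | intermediate
26 | angelic acid, (Z)-2-methylbut-2-enoic acid | C/C=C(/C)C(=O)O | starting material
27 | 9β-angeloyloxy-3β-(tert-butyldimethylsilyloxy)-10α-hydroxygermacra-4Z,11(13)-dien-12,6α-olide | C=C1C(=O)O[C@@H]2/C=C(/C)[C@@H](O[Si](C)(C)C(C)(C)C)CC[C@](C)(O)[C@@H](OC(=O)/C(C)=C\C)C[C@@H]12 | intermediate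
28 | 9β-angeloyloxy-3β,10α-dihydroxygermacra-4Z,11(13)-dien-12,6α-olide (CNP0549192.1) | C=C1C(=O)O[C@@H]2/C=C(/C)[C@@H](O)CC[C@](C)(O)[C@@H](OC(=O)/C(C)=C\C)C[C@@H]12 | target

**Step count and risks**

Total steps: 17. Longest linear sequence: 16 (steps 1–3 and 5–17; step 4 is the one-step branch to 9).

The three steps most likely to fail:

Step 10 (key step). What may go wrong: heterolytic fragmentation of the potassium alkoxide instead of the [3,3] shift, leakage through a boat transition state (loss of C9 control), O-alkylation, or conformational equilibration of the crown-complexed enolate before alkylation (loss of C7 control). The fallback sets out from 14 and returns at 17. Compound 14 is silylated (Me3SiCl, imidazole) to the trimethylsilyl ether of 14 F1. A neutral thermal siloxy-Cope rearrangement (toluene, sealed tube, about 200 °C) then gives the ten-membered trimethylsilyl enol ether F2 through the same chair. MeLi in THF releases the regiodefined lithium enolate F3, which is alkylated with methyl bromoacetate (THF/DMPU, −78 °C) to give 17.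

Step 12. What may go wrong: hydride delivery to the wrong face of the C6 carbonyl (this would lead to the cis-fused lactone series), or slow backside attack at C1 of the epoxide from inside the ring. The fallback sets out from 17 and returns at 19. Ketone 17 is reduced before epoxidation under Luche conditions (NaBH4, CeCl3·7H2O), and the 6β-alcohol is allowed to close to the cis-fused 6β-lactone F4. LiOH opens it to the 6β-hydroxy acid F5. Mitsunobu lactonisation (PPh3, DIAD) activates the allylic C6 hydroxyl and closes the ring with inversion, giving the trans-fused 6α-lactone F6. mCPBA then gives the 1β,10α-epoxy lactone F7, and LiAlH4 reduces lactone and epoxide together to triol 19.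

Step 5. What may go wrong: low enantioselectivity with the β-aryloxyalkenyl boronate, or protodeboronation outrunning transmetalation. The fallback sets out from 9 and 7 and returns at 11. The 1,4-addition is run without a chiral ligand ([Rh(OH)(C8H12)]2, KOH, dioxane/H2O) to give the racemic ketone F8. CBS reduction with the (R)-configured methyl oxazaborolidine and BH3·SMe2 then fixes C3 as S by catalyst control in both enantiomers. The cis alcohol is 11 itself (at most half of the material), and the trans diastereomer F9 is removed by chromatography.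

Further compounds
F1 | step 10 | trimethylsilyl ether of 14 | C=C[C@]1(O[Si](C)(C)C)C=C(C)[C@@H](O[Si](C)(C)C(C)(C)C)C[C@H]1/C(C)=C/Oc1ccc(OC)cc1
F2 | step 10 | (1(10)E,4Z,6Z)-6-(trimethylsilyloxy)cyclodecatriene (silyl enol ether corresponding to 16) | C1/C=C(\O[Si](C)(C)C)/C=C(C)\[C@@H](O[Si](C)(C)C(C)(C)C)C/C=C(\C)[C@H]1Oc2ccc(OC)cc2
F3 | step 10 | lithium enolate corresponding to 16 | C1/C=C(\[O-])/C=C(C)\[C@@H](O[Si](C)(C)C(C)(C)C)C/C=C(\C)[C@H]1Oc2ccc(OC)cc2.[Li+]
F4 | step 12 | 3β-(tert-butyldimethylsilyloxy)-9β-(4-methoxyphenoxy)-13-norgermacra-1(10)E,4Z-dien-12,6β-olide (cis-fused) | C1C(=O)O[C@H]2/C=C(/C)[C@@H](O[Si](C)(C)C(C)(C)C)C/C=C(\C)[C@@H](Oc3ccc(OC)cc3)C[C@@H]12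
F5 | step 12 | 6β-hydroxy acid from F4 | OC(=O)C[C@@H]1C[C@H](Oc2ccc(OC)cc2)/C(C)=C/C[C@H](O[Si](C)(C)C(C)(C)C)/C(C)=C\[C@@H]1O
F6 | step 12 | 3β-(tert-butyldimethylsilyloxy)-9β-(4-methoxyphenoxy)-13-norgermacra-1(10)E,4Z-dien-12,6α-olide (trans-fused) | C1C(=O)O[C@@H]2/C=C(/C)[C@@H](O[Si](C)(C)C(C)(C)C)C/C=C(\C)[C@@H](Oc3ccc(OC)cc3)C[C@@H]12
F7 | step 12 | 1β,10α-epoxide of F6 | C1C(=O)O[C@@H]2/C=C(/C)[C@@H](O[Si](C)(C)C(C)(C)C)C[C@H]3O[C@]3(C)[C@@H](Oc4ccc(OC)cc4)C[C@@H]12
F8 | step 5 | racemic 10 | COC1(OC)C=C(C)C(=O)CC1/C(C)=C/Oc1ccc(OC)cc1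
F9 | step 5 | (1S,5R)-diastereomer of 11 (trans) | COC1(OC)C=C(C)[C@@H](O)C[C@@H]1/C(C)=C/Oc1ccc(OC)cc1
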